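**Retrosynthetic overview**
- The last step is one acid treatment that frees the C15 acid and strips a traceless silyl group from the vinyl. Before it, a samarium-mediated aldol / Evans–Tishchenko / lactonisation cascade on an open-chain keto-aldehyde closes the cyclohexane (C7–C8), sets C6, C7 and C8, and installs the tiglate and the γ-lactone.
- The keto-aldehyde comes from a δ-lactol: the C6–C7 bond is made with a 2-(methoxycarbonyl)allyl-indium reagent (homoenolate-type d3 nucleophile), followed by double oxidation.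
- Key bond C5–C4: a lactone enolate is joined to the α-carbon of an acrylate, using tert-butyl 3-nitroacrylate as an acrylate α-cation (a2, enolonium-type) equivalent. Loss of HNO2 gives the C5 acrylate directly.
- The quaternary centre C10 comes from a copper-catalysed enantioselective conjugate addition of a 1-silylvinyl-alane to anhydromevalonolactone.
- Ring order: δ-lactone template (steps 2–3), opened (steps 4–6), then cyclohexane and finally γ-lactone (step 7).

Assumption: elemane locants of the target are used throughout (C10 quaternary with C14 methyl and C1=C2 vinyl; C9 H2; C8 O-tigloyl; C7; C6 lactone O; C5; C11(=C13)–C12 lactone; C4(=C3)–C15 acid), and 4-methyl-5,6-dihydro-2H-pyran-2-one (4) is taken as purchasable.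

**Step 1**
Reactants: 1 tert-butyl prop-2-enoate
Product: 3 tert-butyl (2E)-3-nitroprop-2-enoate, via iodo-nitro ester 2 (not isolated)
Conditions: AgNO2, I2, Et2O, 0 °C → rt; then Et3N, 0 °C
Reagents that add atoms: silver nitrite, [Ag+].[O-]N=O
Why: Hassner-type nitro-iodination, in which nitryl iodide (from AgNO2/I2) adds across the acrylate with NO2 at the terminal carbon and Et3N then eliminates HI from the α-iodo ester to give the conjugated (E)-nitroalkene; no stereocentre is formed.

**Step 2**
Reactants: 4 4-methyl-5,6-dihydro-2H-pyran-2-one; 5 ethynyl(trimethyl)silane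
Product: 7 (4R)-4-methyl-4-[1-(trimethylsilyl)ethenyl]oxan-2-one, via vinylalane 6 (not isolated)
Conditions: 5, i-Bu2AlH, hexane/THF, 55 °C; then 4, Cu(OTf)2 (5 mol %), chiral sulfonate-imidazolinium NHC precursor (5 mol %), THF, −30 → 4 °C; aq. potassium sodium tartrate
Reagents that add atoms: none
Why: Proposed new method: copper–NHC-catalysed enantioselective conjugate addition of an α-silylvinylaluminium (made by hydroalumination that places Al and Si on the same carbon), established for β-methyl cyclic enones, is extended to the β-methyl unsaturated δ-lactone, which has the same rigid s-trans acceptor geometry and is activated by the Lewis-acidic alane (closest known reactions: that enone addition and copper-catalysed asymmetric conjugate additions to 5,6-dihydropyran-2-one), the chiral NHC–copper complex selecting the alkene face so that C10 is formed as the (4R)-lactone.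

**Step 3**
Reactants: 7 (4R)-4-methyl-4-[1-(trimethylsilyl)ethenyl]oxan-2-one; 3 tert-butyl (2E)-3-nitroprop-2-enoate
Product: 9 tert-butyl 2-{(3S,4R)-4-methyl-2-oxo-4-[1-(trimethylsilyl)ethenyl]oxan-3-yl}prop-2-enoate, via nitro ester 8 (not isolated)
Conditions: LiN(i-Pr)2, THF, −78 °C; 3, −78 °C; AcOH; then DBU, CH2Cl2, 0 °C
Reagents that add atoms: none
Why: Michael addition of the lithium lactone enolate to the nitroalkene carbon that is α to the ester, then E1cB loss of nitrite (β-nitroacrylate as acrylate α-cation equivalent, McMurry-type α-methylene chemistry), joins two carbons that are both normally nucleophilic; the electrophile enters C5 anti to the bulky 1-silylvinyl group on the neighbouring quaternary carbon, giving the lactone with acrylate and silylvinyl trans (3S,4R).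

**Step 4**
Reactants: 9 tert-butyl 2-{(3S,4R)-4-methyl-2-oxo-4-[1-(trimethylsilyl)ethenyl]oxan-3-yl}prop-2-enoate
Product: 10 tert-butyl 2-{(3S,4R)-2-hydroxy-4-methyl-4-[1-(trimethylsilyl)ethenyl]oxan-3-yl}prop-2-enoate (lactol)
Conditions: i-Bu2AlH (1.1 equiv), CH2Cl2, −78 °C; aq. potassium sodium tartrate
Reagents that add atoms: none
Why: Partial DIBAL reduction of the lactone to the lactol at −78 °C, where the hindered tert-butyl acrylate reacts much more slowly; C5 and C10 are untouched and the new hemiacetal centre is destroyed again in step 6.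

**Step 5**
Reactants: 10 lactol; 11 methyl 2-(bromomethyl)prop-2-enoate
Product: 12 1-tert-butyl 7-methyl (3S)-4-hydroxy-3-[(3R)-1-hydroxy-3-methyl-4-(trimethylsilyl)pent-4-en-3-yl]-2,6-dimethylideneheptanedioate (both C4 epimers)
Conditions: In powder, THF/H2O (1:1), rt
Reagents that add atoms: none
Why: Aqueous indium Barbier allylation of the lactol through its open hydroxy-aldehyde form, in which the 2-(methoxycarbonyl)allyl-indium species (a homoenolate-type d3 nucleophile) attacks C6 through its γ-carbon under neutral conditions that leave the epimerisable C5 alone; the new C6 carbinol centre is oxidised away in step 6.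

**Step 6**
Reactants: 12 diol diester
Product: 13 1-tert-butyl 7-methyl (3S)-3-[(3R)-3-methyl-1-oxo-4-(trimethylsilyl)pent-4-en-3-yl]-2,6-dimethylidene-4-oxoheptanedioate
Conditions: Dess–Martin periodinane (3 equiv), pyridine, CH2Cl2, 0 °C → rt
Reagents that add atoms: none
Why: Dess–Martin oxidation of the secondary C6 and primary C8 alcohols under pyridine-buffered, non-enolising conditions gives the 1,5-keto-aldehyde without epimerising C5 or moving the exocyclic double bonds.

**Step 7**
Reactants: 13 keto-aldehyde diester; 14 (2E)-2-methylbut-2-enal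
Product: 17 tert-butyl 2-{(3aR,4R,6R,7S,7aR)-6-methyl-3-methylidene-4-{[(2E)-2-methylbut-2-enoyl]oxy}-2-oxo-6-[1-(trimethylsilyl)ethenyl]octahydro-1-benzofuran-7-yl}prop-2-enoate, via ketol 15 (not isolated), via hydroxy ester 16 (not isolated)
Conditions: SmI2 (0.3 equiv; premixed with 14, 6 equiv), THF, −10 °C → rt; then PPTS, CH2Cl2, rt
Reagents that add atoms: none
Why: Proposed new method: the trivalent samarium alkoxide formed from SmI2 and the aldehyde enolises the doubly activated C7–H2, a reversible 6-enolendo aldol onto the C8 aldehyde closes the cyclohexane, and only the aldolate whose O8 is axial (chair fixed by the equatorial silylvinyl, C5 and C7 groups) can add tiglic aldehyde and pass the hemiacetal hydride intramolecularly to the β-face of C6 (Evans–Tishchenko), which fixes C7 (equatorial), C8 (O axial, cis to C14) and C6 (OH equatorial, anti to O8) and puts the tiglate on O8 in the same event, after which the C6 alkoxide lactonises onto the methyl ester; closest known reactions are the SmI2-catalysed Evans–Tishchenko reduction of β-hydroxy ketones and lanthanide-catalysed direct aldol–Tishchenko reactions.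

**Step 8**
Reactants: 17 silylated tert-butyl ester lactone
Product: 18 2-{(3aR,4R,6S,7R,7aR)-6-ethenyl-6-methyl-3-methylidene-4-{[(2E)-2-methylbut-2-enoyl]oxy}-2-oxooctahydro-1-benzofuran-7-yl}prop-2-enoic acid (target)
Conditions: CF3CO2H/CH2Cl2 (1:1), 0 °C → rt; evaporation
Reagents that add atoms: none
Why: Trifluoroacetic acid cleaves the tert-butyl ester (loss of isobutene) and protodesilylates the α-silylvinyl group by ipso-protonation and loss of silicon, leaving the tiglate, the α-methylene lactone and all five stereocentres unchanged.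

**Compound list**
1 | tert-butyl prop-2-enoate (tert-butyl acrylate) | C=CC(=O)OC(C)(C)C | starting material
2 | tert-butyl 2-iodo-3-nitropropanoate (racemic) | [O-][N+](=O)CC(I)C(=O)OC(C)(C)C | intermediate (not isolated)
3 | tert-butyl (2E)-3-nitroprop-2-enoate | [O-][N+](=O)/C=C/C(=O)OC(C)(C)C | intermediate
4 | 4-methyl-5,6-dihydro-2H-pyran-2-one (anhydromevalonolactone) | CC1=CC(=O)OCC1 | starting material
5 | ethynyl(trimethyl)silane | C#C[Si](C)(C)C | starting material
6 | diisobutyl[1-(trimethylsilyl)ethenyl]aluminium | C=C([Si](C)(C)C)[Al](CC(C)C)CC(C)C | intermediate (not isolated)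
7 | (4R)-4-methyl-4-[1-(trimethylsilyl)ethenyl]oxan-2-one | C=C([Si](C)(C)C)[C@]1(C)CCOC(=O)C1 | intermediate
8 | tert-butyl 2-{(3S,4R)-4-methyl-2-oxo-4-[1-(trimethylsilyl)ethenyl]oxan-3-yl}-3-nitropropanoate (both epimers at the ester α-carbon) | C=C([Si](C)(C)C)[C@]1(C)CCOC(=O)[C@H]1C(C[N+](=O)[O-])C(=O)OC(C)(C)C | intermediate (not isolated)
9 | tert-butyl 2-{(3S,4R)-4-methyl-2-oxo-4-[1-(trimethylsilyl)ethenyl]oxan-3-yl}prop-2-enoate (acrylate trans to silylvinyl) | C=C([Si](C)(C)C)[C@]1(C)CCOC(=O)[C@H]1C(=C)C(=O)OC(C)(C)C | intermediate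
10 | tert-butyl 2-{(3S,4R)-2-hydroxy-4-methyl-4-[1-(trimethylsilyl)ethenyl]oxan-3-yl}prop-2-enoate (lactol, both anomers) | C=C([Si](C)(C)C)[C@]1(C)CCOC(O)[C@H]1C(=C)C(=O)OC(C)(C)C | intermediate
11 | methyl 2-(bromomethyl)prop-2-enoate | C=C(CBr)C(=O)OC | starting material
12 | 1-tert-butyl 7-methyl (3S)-4-hydroxy-3-[(3R)-1-hydroxy-3-methyl-4-(trimethylsilyl)pent-4-en-3-yl]-2,6-dimethylideneheptanedioate (both C4 epimers; elemane 5S,10R) | C=C([Si](C)(C)C)[C@](C)(CCO)[C@H](C(=C)C(=O)OC(C)(C)C)C(O)CC(=C)C(=O)OC | intermediate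
13 | 1-tert-butyl 7-methyl (3S)-3-[(3R)-3-methyl-1-oxo-4-(trimethylsilyl)pent-4-en-3-yl]-2,6-dimethylidene-4-oxoheptanedioate (C6 ketone, C8 aldehyde) | C=C([Si](C)(C)C)[C@](C)(CC=O)[C@H](C(=C)C(=O)OC(C)(C)C)C(=O)CC(=C)C(=O)OC | intermediate
14 | (2E)-2-methylbut-2-enal (tiglic aldehyde) | C/C=C(\C)C=O | starting material
15 | methyl 2-{(1R,3S,4R,6R)-3-[1-(tert-butoxycarbonyl)ethenyl]-6-hydroxy-4-methyl-2-oxo-4-[1-(trimethylsilyl)ethenyl]cyclohexyl}prop-2-enoate (ketol; elemane 5S,7R,8R,10R; 8-OH axial, cis to C14) | C=C([Si](C)(C)C)[C@]1(C)C[C@@H](O)[C@@H](C(=C)C(=O)OC)C(=O)[C@H]1C(=C)C(=O)OC(C)(C)C | intermediate (not isolated)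
16 | (1R,2S,3R,4S,5R)-4-[1-(tert-butoxycarbonyl)ethenyl]-3-hydroxy-2-[1-(methoxycarbonyl)ethenyl]-5-methyl-5-[1-(trimethylsilyl)ethenyl]cyclohexyl (2E)-2-methylbut-2-enoate (elemane 5S,6R,7S,8R,10R) | C=C([Si](C)(C)C)[C@]1(C)C[C@@H](OC(=O)/C(C)=C/C)[C@@H](C(=C)C(=O)OC)[C@H](O)[C@H]1C(=C)C(=O)OC(C)(C)C | intermediate (not isolated)
17 | tert-butyl 2-{(3aR,4R,6R,7S,7aR)-6-methyl-3-methylidene-4-{[(2E)-2-methylbut-2-enoyl]oxy}-2-oxo-6-[1-(trimethylsilyl)ethenyl]octahydro-1-benzofuran-7-yl}prop-2-enoate (elemane 5S,6R,7R,8R,10R) | C=C([Si](C)(C)C)[C@]1(C)C[C@@H](OC(=O)/C(C)=C/C)[C@H]2C(=C)C(=O)O[C@@H]2[C@H]1C(=C)C(=O)OC(C)(C)C | intermediate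
18 | 2-{(3aR,4R,6S,7R,7aR)-6-ethenyl-6-methyl-3-methylidene-4-{[(2E)-2-methylbut-2-enoyl]oxy}-2-oxooctahydro-1-benzofuran-7-yl}prop-2-enoic acid (elemane 5R,6R,7R,8R,10S) | C=C[C@]1(C)C[C@@H](OC(=O)/C(C)=C/C)[C@H]2C(=C)C(=O)O[C@@H]2[C@H]1C(=C)C(=O)O | target

**Totals**
Total step count: 8. Longest linear sequence: 7 (steps 2–8); step 1 is a one-step branch that feeds step 3.

**Three steps most likely to fail**

Step 2. The lactone is a weaker acceptor than the enones for which this catalyst is known, so conversion or ee may be low. Fallback, from 4 back to 7: add the cuprate made from [1-(trimethylsilyl)vinyl]magnesium bromide and CuI (Me3SiCl, THF, −40 °C) to 4 to obtain racemic lactone F1. Open it with (S)-1-phenylethylamine/AlMe3 to the diastereomeric hydroxy amides, separate the (3R)-hydroxy amide F2 by crystallisation or chromatography, and relactonise it with TsOH in toluene at 80 °C. This returns 7 and the amine; classical resolution replaces asymmetric catalysis.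

Step 3. A neopentyl-type enolate must attack the nitroalkene. Facial selectivity next to the quaternary centre and base-induced migration of the new C4=C3 bond are the weak points. Fallback, from 7 back to 9, with the polarity roles exchanged: brominate the lithium enolate of 7 with 1,2-dibromotetrachloroethane to the α-bromo lactone F3, so that the lactone α-carbon is now the electrophile. Couple it with [1-(tert-butoxycarbonyl)ethenyl]zinc bromide F4 (from tert-butyl 2-bromoacrylate and Zn dust, THF) under NiCl2(dme)/bis(oxazolinyl)pyridine catalysis in DMA at room temperature. This Negishi coupling of an α-halo carbonyl runs through a C5 radical that is captured anti to the silylvinyl group, and gives 9 without a nitro intermediate.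

Step 7. The cascade needs samarium enolisation at C7 only, a reversible aldol, and a hydride transfer in which the hemiacetal bridges O8 and C6 on the face that carries the axial C14 methyl, so a boat-like transfer is required. Dehydration of ketol 15 or a crossed Tishchenko reaction of the aldehydes may win. Fallback, from 9 back to 17, by the thermodynamic 8-oxo way:
- Reduce 9 with LiBH4 (THF, 0 °C) to diol F5.
- TEMPO/PhI(OAc)2 oxidises the less hindered C8 carbinol and lactonises to the isomeric δ-lactone F6.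
- i-Bu2AlH (−78 °C) gives lactol F7.
- Indium Barbier reaction with 11 gives diol F8.
- Dess–Martin oxidation gives keto-aldehyde F9 (C8 ketone, C6 aldehyde).
- Pyrrolidinium acetate, then PPTS, effects aldol ring closure under thermodynamic control (C5, C6-O and C7 substituents all equatorial) and trans-lactonisation to 8-oxo lactone F10.
- NaBH4/CeCl3·7H2O (MeOH, −78 °C) attacks C8 from the open α-face, the β-face being blocked by the axial C14 methyl, to give 8β-alcohol F11.
- Tigloyl chloride, Et3N and DMAP give 17.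

Here C6 and C7 are set thermodynamically and C8 by simple face-selective hydride addition, at the price of four extra steps.

**Further compounds**
F1 | step 2 | racemic 4-methyl-4-[1-(trimethylsilyl)ethenyl]oxan-2-one | C=C([Si](C)(C)C)C1(C)CCOC(=O)C1
F2 | step 2 | (3R)-5-hydroxy-3-methyl-N-[(1S)-1-phenylethyl]-3-[1-(trimethylsilyl)ethenyl]pentanamide | C=C([Si](C)(C)C)[C@](C)(CCO)CC(=O)N[C@@H](C)c1ccccc1
F3 | step 3 | (4S)-3-bromo-4-methyl-4-[1-(trimethylsilyl)ethenyl]oxan-2-one (both C3 epimers) | C=C([Si](C)(C)C)[C@]1(C)CCOC(=O)C1Br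
F4 | step 3 | [1-(tert-butoxycarbonyl)ethenyl]zinc bromide | C=C([Zn]Br)C(=O)OC(C)(C)C
F5 | step 7 | tert-butyl 2-[(3S,4R)-1,6-dihydroxy-4-methyl-5-(trimethylsilyl)hex-5-en-3-yl... ] i.e. tert-butyl (3S)-3-(hydroxymethyl)-2-methylidene-4-methyl-4-(2-hydroxyethyl)-5-(trimethylsilyl)hex-5-enoate (diol from reduction of 9; elemane 5S,10R) | C=C([Si](C)(C)C)[C@](C)(CCO)[C@@H](CO)C(=C)C(=O)OC(C)(C)C
F6 | step 7 | tert-butyl 2-{(3S,4R)-4-methyl-6-oxo-4-[1-(trimethylsilyl)ethenyl]oxan-3-yl}prop-2-enoate (isomeric δ-lactone, C8 carbonyl) | C=C([Si](C)(C)C)[C@]1(C)CC(=O)OC[C@H]1C(=C)C(=O)OC(C)(C)C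
F7 | step 7 | tert-butyl 2-{(3S,4R)-6-hydroxy-4-methyl-4-[1-(trimethylsilyl)ethenyl]oxan-3-yl}prop-2-enoate (lactol, both anomers) | C=C([Si](C)(C)C)[C@]1(C)CC(O)OC[C@H]1C(=C)C(=O)OC(C)(C)C
F8 | step 7 | open-chain diol diester with C8 carbinol (both epimers) and C6 primary alcohol (elemane 5S,10R) | C=C([Si](C)(C)C)[C@](C)(CC(O)CC(=C)C(=O)OC)[C@@H](CO)C(=C)C(=O)OC(C)(C)C
F9 | step 7 | open-chain keto-aldehyde diester with C8 ketone and C6 aldehyde (elemane 5S,10R) | C=C([Si](C)(C)C)[C@](C)(CC(=O)CC(=C)C(=O)OC)[C@@H](C=O)C(=C)C(=O)OC(C)(C)C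
F10 | step 7 | tert-butyl 2-{(3aS,6R,7S,7aR)-6-methyl-3-methylidene-2,4-dioxo-6-[1-(trimethylsilyl)ethenyl]octahydro-1-benzofuran-7-yl}prop-2-enoate (8-oxo trans-lactone; elemane 5S,6R,7S,10R) | C=C([Si](C)(C)C)[C@]1(C)CC(=O)[C@H]2C(=C)C(=O)O[C@@H]2[C@H]1C(=C)C(=O)OC(C)(C)C
F11 | step 7 | tert-butyl 2-{(3aR,4R,6R,7S,7aR)-4-hydroxy-6-methyl-3-methylidene-2-oxo-6-[1-(trimethylsilyl)ethenyl]octahydro-1-benzofuran-7-yl}prop-2-enoate (8β-alcohol; elemane 5S,6R,7R,8R,10R) | C=C([Si](C)(C)C)[C@]1(C)C[C@@H](O)[C@H]2C(=C)C(=O)O[C@@H]2[C@H]1C(=C)C(=O)OC(C)(C)C
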